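**Retrosynthetic overview**
- The target comes from one global Pd hydrogenolysis of an 18-membered benzoin acetate. This removes C–OAc, C=O and O-benzyl and turns two former carbonyl carbons into the A/D CH2–CH2 bridge.
- The macrocycle comes from an NHC-catalysed intramolecular crossed benzoin of an open-chain dialdehyde. The ring-D formyl carbon, as a Breslow acyl anion equivalent, attacks the ring-A formyl carbon.
- The dialdehyde comes from an SNAr ether (ring-C phenol plus 4-fluorobenzaldehyde) after a B-alkyl Suzuki coupling has set the saturated B/C bridge.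
- The two coupling partners come from an SNAr of 3-bromophenol on 2-fluoro-3-methoxybenzaldehyde and a Wittig methylenation of 4-benzyloxy-3-hydroxybenzaldehyde.
- Ring order: all four arenes are bought. The only ring formed is the macrocycle, in the penultimate step.

Assumption: the SMILES has no stereodescriptor, and the molecule has no stereocentre and no configurationally stable axis or plane (the 18-membered ring flips freely). It is therefore made as the one achiral compound drawn.
Ring labels: A = methoxy ring, B = meta-linked ring, C = phenol ring, D = para-linked ring.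

**Step 1**
Reactants: 1 2-fluoro-3-methoxybenzaldehyde; 2 3-bromophenol
Product: 3 2-(3-bromophenoxy)-3-methoxybenzaldehyde
Conditions: K2CO3, DMSO, 110 °C
Reagents that add atoms: none
Why: Nucleophilic aromatic substitution (SNAr): the fluoride is ortho to the formyl group, which stabilises the Meisenheimer adduct, so the phenoxide of 2 displaces it while the unactivated C–Br bond is untouched; no stereocentre is formed.

**Step 2**
Reactants: 4 4-(benzyloxy)-3-hydroxybenzaldehyde
Product: 5 2-(benzyloxy)-5-ethenylphenol
Conditions: MePPh3Br (1.3 equiv), KOtBu (2.4 equiv), THF, 0 °C to rt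
Reagents that add atoms: methyltriphenylphosphonium bromide, C[P+](c1ccccc1)(c1ccccc1)c1ccccc1.[Br-]
Why: Wittig methylenation: the extra base carries the phenol as a phenoxide that is meta to the formyl group and so does not deactivate it, and the non-stabilised ylide turns CHO into CH=CH2; no stereocentre is formed.

**Step 3**
Reactants: 5 2-(benzyloxy)-5-ethenylphenol; 3 2-(3-bromophenoxy)-3-methoxybenzaldehyde
Product: 7 2-{3-[2-(4-benzyloxy-3-hydroxyphenyl)ethyl]phenoxy}-3-methoxybenzaldehyde, via bis-9-BBN adduct 6 (not isolated)
Conditions: 9-BBN (2.2 equiv), THF, 0 °C to rt; then 3 M aq K3PO4, then 3, Pd(dppf)Cl2 (5 mol %), DMF, 60 °C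
Reagents that add atoms: none
Why: Anti-Markovnikov hydroboration followed by B-alkyl Suzuki–Miyaura coupling: 9-BBN places boron on the terminal carbon (the phenol is borylated in passing and freed by the aqueous base, which also destroys left-over B–H before aldehyde 3 is added) and Pd joins the primary alkylborane to the aryl bromide, giving directly the saturated, flexible B/C bridge that ring closure needs, because by simple geometry a trans-stilbene at this meta,meta' position would hold the two ether oxygens too far apart; no stereocentre is formed.

**Step 4**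
Reactants: 7 2-{3-[2-(4-benzyloxy-3-hydroxyphenyl)ethyl]phenoxy}-3-methoxybenzaldehyde; 8 4-fluorobenzaldehyde
Product: 9 2-(3-{2-[4-benzyloxy-3-(4-formylphenoxy)phenyl]ethyl}phenoxy)-3-methoxybenzaldehyde (seco-dialdehyde)
Conditions: K2CO3, DMF, 110 °C
Reagents that add atoms: none
Why: SNAr: the para-formyl group activates the fluoride of 8 towards the ring-C phenoxide, and the non-enolisable ring-A aldehyde, the benzyl ether and the existing diaryl ether are inert to carbonate; no stereocentre is formed.

**Step 5 (key step)**
Reactants: 9 seco-dialdehyde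
Product: 12 macrocyclic benzoin acetate (racemic), via Breslow enaminol 10 (not isolated), via macrocyclic benzoin 11 (not isolated)
Conditions: 2-(pentafluorophenyl)-6,7-dihydro-5H-pyrrolo[2,1-c][1,2,4]triazol-2-ium BF4 (30 mol %), DBU (30 mol %), degassed THF, 40 °C, 9 added by syringe pump over 20 h (final 3 mM); AcOH quench, concentrate; Ac2O, Et3N, cat. DMAP, same flask, rt
Reagents that add atoms: acetic anhydride, CC(=O)OC(C)=O
Why: Proposed new method: an 18-membered ring has not been closed by an NHC benzoin reaction, but the carbene adds to the unhindered ring-D aldehyde and proton transfer gives Breslow enaminol 10, an acyl anion equivalent whose former carbonyl carbon is now nucleophilic and attacks the ortho-substituted ring-A aldehyde (which bulky N-C6F5 triazolylidenes use as acceptor only), and loss of the carbene gives 11; every step is reversible, so oligomers are corrected to the unstrained monomeric ring at 3 mM, acetylation then blocks the retro-benzoin and air oxidation, and the new carbinol centre (racemic) and the ketone/carbinol regiochemistry are both erased in step 6; the closest known reaction types are the chemoselective intermolecular crossed benzoin with ortho-substituted acceptors, the intramolecular crossed benzoin to five- and six-membered rings, and the cyanide-catalysed cyclo-oligomerisation of aromatic dialdehydes to macrocyclic cyclobenzoins.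

**Step 6**
Reactants: 12 macrocyclic benzoin acetate
Product: 13 target macrocyclic bis(bibenzyl) CNP0309263.0
Conditions: H2 (4 atm), 10 % Pd/C, AcOH–EtOAc, cat. HClO4, 50 °C
Reagents that add atoms: none
Why: Catalytic hydrogenolysis and hydrogenation over Pd in acid: the benzylic α-keto C–OAc bond and the O-benzyl group cleave first and the remaining p-aryloxyphenyl ketone is reduced through its benzylic alcohol to CH2, so both former carbonyl carbons end as the CH2–CH2 bridge, the only stereocentre of the route disappears, and the diaryl ethers, OMe and arenes are inert to Pd under these conditions.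

**Compound list**
1 | 2-fluoro-3-methoxybenzaldehyde | COc1cccc(C=O)c1F | starting material
2 | 3-bromophenol | Oc1cccc(Br)c1 | starting material
3 | 2-(3-bromophenoxy)-3-methoxybenzaldehyde | COc1cccc(C=O)c1Oc1cccc(Br)c1 | intermediate
4 | 4-(benzyloxy)-3-hydroxybenzaldehyde | O=Cc1ccc(OCc2ccccc2)c(O)c1 | starting material
5 | 2-(benzyloxy)-5-ethenylphenol | C=Cc1ccc(OCc2ccccc2)c(O)c1 | intermediate
6 | bis-9-BBN adduct (primary alkyl-9-BBN, phenol as O-9-BBN borinate) | C(Cc1ccc(OCc2ccccc2)c(OB2C3CCCC2CCC3)c1)B1C2CCCC1CCC2 | intermediate
7 | 2-{3-[2-(4-benzyloxy-3-hydroxyphenyl)ethyl]phenoxy}-3-methoxybenzaldehyde | COc1cccc(C=O)c1Oc1cccc(CCc2ccc(OCc3ccccc3)c(O)c2)c1 | intermediate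
8 | 4-fluorobenzaldehyde | O=Cc1ccc(F)cc1 | starting material
9 | 2-(3-{2-[4-benzyloxy-3-(4-formylphenoxy)phenyl]ethyl}phenoxy)-3-methoxybenzaldehyde | COc1cccc(C=O)c1Oc1cccc(CCc2ccc(OCc3ccccc3)c(Oc3ccc(C=O)cc3)c2)c1 | intermediate
10 | Breslow enaminol of the ring-D aldehyde of 9 with the N-C6F5 pyrrolotriazolylidene (ring-A CHO free) | COc1cccc(C=O)c1Oc1cccc(CCc2ccc(OCc3ccccc3)c(Oc3ccc(cc3)C(O)=C3N(c4c(F)c(F)c(F)c(F)c4F)N=C4CCCN34)c2)c1 | intermediate
11 | macrocyclic benzoin (18-membered ring; ring D–C(=O)–CH(OH)–ring A, racemic; OBn on ring C) | COc1cccc2c1Oc1cccc(c1)CCc1ccc(OCc3ccccc3)c(c1)Oc1ccc(cc1)C(=O)C2O | intermediate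
12 | macrocyclic benzoin acetate (as 11 with CH(OAc), racemic) | COc1cccc2c1Oc1cccc(c1)CCc1ccc(OCc3ccccc3)c(c1)Oc1ccc(cc1)C(=O)C2OC(C)=O | intermediate
13 | target CNP0309263.0 (achiral) | COc1cccc2c1Oc1cccc(c1)CCc1ccc(O)c(c1)Oc1ccc(cc1)CC2 | target

**Total step count:** 6.
**Longest linear sequence:** 5 (4 → 5 → 7 → 9 → 12 → 13; the branch 1 + 2 → 3 joins at step 3).

**Three steps most likely to fail**

Step 5 (macrocyclic benzoin) is the largest risk. The electron-rich aldehydes may react slowly, the catalyst may die at high dilution, or oligomers may persist. The fallback sets out from 9 and returns at 13. Dialdehyde 9 is added slowly to low-valent titanium (TiCl4, Zn, pyridine, THF, reflux). Both carbonyl carbons are reduced to ketyl radical anions, which are again polarity-inverted carbonyl carbons. They couple and are deoxygenated to the macrocyclic stilbene F1 (E/Z mixture; either geometry should fit the A/D bridge). Neutral hydrogenation (H2, Pd/C, EtOAc) then saturates the C=C and cleaves the benzyl ether to give 13.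

Step 6 (four reductive events in one flask) could stall at the ketone or the alcohol, or suffer acid-induced rearrangement. The fallback sets out from 12 and returns at 13, removing the oxygens one at a time by non-catalytic methods.
- SmI2 (THF–MeOH, –78 °C) cleaves the α-acetoxy group to give the macrocyclic deoxybenzoin F2.
- Ionic hydrogenation (Et3SiH, TFA, CH2Cl2) takes the aryl ketone to CH2, giving the O-benzyl ether of the target F3.
- Neutral H2, Pd/C debenzylation gives 13.

Step 3 (hydroboration and sp3–sp2 coupling with a free phenol and an aldehyde partner) could give protodeboronation or low conversion. The fallback sets out from 3 and 5 and returns at 7. A Heck reaction (Pd(OAc)2, P(o-tol)3, Et3N, DMF, 100 °C) gives the (E)-stilbene F4. Its C=C alone is then hydrogenated (H2 1 atm, Pd/C poisoned with Ph2S, EtOAc), leaving the aldehyde and benzyl ether intact, to give 7.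

**Further compounds**
F1 | step 5 | macrocyclic stilbene (ring A–CH=CH–ring D, OBn on ring C, E/Z mixture) | COc1cccc2c1Oc1cccc(c1)CCc1ccc(OCc3ccccc3)c(c1)Oc1ccc(cc1)C=C2
F2 | step 6 | macrocyclic deoxybenzoin (ring D–C(=O)–CH2–ring A, OBn on ring C) | COc1cccc2c1Oc1cccc(c1)CCc1ccc(OCc3ccccc3)c(c1)Oc1ccc(cc1)C(=O)C2
F3 | step 6 | O-benzyl ether of the target | COc1cccc2c1Oc1cccc(c1)CCc1ccc(OCc3ccccc3)c(c1)Oc1ccc(cc1)CC2
F4 | step 3 | 2-{3-[(E)-2-(4-benzyloxy-3-hydroxyphenyl)ethenyl]phenoxy}-3-methoxybenzaldehyde | COc1cccc(C=O)c1Oc1cccc(/C=C/c2ccc(OCc3ccccc3)c(O)c2)c1
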